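The target at its plateau, 34.6% of the charge, and a full load of capture agent, 30.0% of it, cannot together hold the partner charged to the south-west flask at 1.00 equiv, so long as each binds one partner.

| flask | starting material | partner | capture agent | temperature | remark | time |
|---|---|---|---|---|---|---|
| south-west | 0.20 M | 1 equiv | 0.060 M | 80 °C | the very flask that is asked about, followed so far |  |
| north | 0.20 M | 1.5 equiv | 0.060 M | 65 °C | run made earlier |  |
| flask | 0.20 M | 1.00 equiv | 0.0600 M | 80 °C |  | 8.0 d |

| run | time / h | target / % | starting material / % |
|---|---|---|---|
| south-west | 15.0 | 28.8 | 22.2 |
| south-west | 25.0 | 32.0 | 10.9 |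
| south-west | 40.0 | 33.7 | 4.2 |
| south-west | 60.0 | 33.9 | 2.1 |
| south-west | 72.0 | 34.5 | 1.5 |
| south-west | 120 | 34.7 | 0 |
| south-west | 192 | 34.6 | 0 |
| north | 3.00 | 1.0 | 94.3 |
| north | 5.00 | 2.3 | 89.4 |
| north | 8.00 | 4.4 | 83.5 |
| north | 12.0 | 8.2 | 73.1 |
| north | 20.0 | 13.6 | 61.2 |
| north | 30.0 | 17.1 | 49.4 |
| north | 40.0 | 19.6 | 40.4 |

(scatter of a reading: 0.5 percentage points)

- additions leave the volume as it is
- a reading or a percentage of target counts all its forms, free or not
- a reading of starting material is of its free form alone

- eta: at 8.0 d add partner, 100% of the amount charged, then wait 15 d
- zeta: at 8.0 d raise the temperature by 15 K, then wait 15 d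
- gamma: change nothing and wait 15 d more
- alpha: at 8.0 d add starting material, 50.0% of the amount charged, then wait 15 d

- target, in percent of the starting material first charged, at 8.0 d
- which option adds most target ("none" when 2 percentage points or less is all one gets) (eta / zeta / gamma / alpha / none)
- target present, in percent of the starting material first charged, after eta
- target present, in percent of the starting material first charged, after zeta

1. The gap of 35.4% is the unplaced partner, the fraction of the partner charge that neither plateau target nor a full capture agent can hold; the partner, level with the starting material, is a co-limiting reagent, so this balance is worth writing.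
2. Time need not be known well, for between 120 h and 192 h the south-west target moved by 0.1 percentage points against a scatter of 0.5 points.
3. The scatter of one reading passes point for point into the unplaced partner, so one reading shifts the gap by about 0.5 points on 35.4%, which leaves the argument standing.
4. The capture charge is the number to weigh, since a capacity lower by 15 points gives a gap of 50.4%, and the partner charge counts point for point; but both are weighed charges.
5. My own reckoning therefore puts target at 8.0 d on the plateau, 34.6%. With starting material read at 0%, this reckoning expects nothing from added partner and a flat line from waiting.
6. The readings cannot say whether the unplaced partner is free or bound. Free partner surviving days at 80 °C seems the poorer bet, so this reckoning takes a bound form, which fresh starting material would not reach and heat might. It names zeta, without a size, where the forecast names alpha.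
7. The forecast gives target at 8.0 d as 34.6% (34.1% to 35.1%), 34.8% after eta (34% to 37%) and 34.4% after zeta (31.5% to 36%), on the ground that “Waiting, extra partner or heat should therefore give almost nothing, though heat might cost a little.”

    starting material → open intermediate (k = 0.00150 /min, Ea = 104 kJ/mol)
    partner → second intermediate (k = 0.00150 /min, Ea = 120 kJ/mol)
    open intermediate + second intermediate → target (k = 0.490 /M/min, Ea = 88.0 kJ/mol)
    2 open intermediate → homo product (k = 0.0870 /M/min, Ea = 73.0 kJ/mol)
    target ⇌ isomer of the product (K = 1.60, k = 0.0160 /min, Ea = 96.0 kJ/mol, ΔH = −67.0 kJ/mol)
    second intermediate + capture agent → trapped intermediate (k = 0.00210 /M/min, Ea = 103 kJ/mol)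
    starting material + target ⇌ idle adduct, settled at all times (K = 14.0 /M, ΔH = −13.0 kJ/mol)
    (constants at 80 °C)

The flask stands at 34.8% of target and the best option is zeta, which adds 21 points and reaches 55.4%, while eta ends at 34.8% and alpha adds 0.64 points. At 192 h the flask has free partner at 0% and capture agent at 74% of its charge, and its isomer of the product holds 55.6%, more than the unplaced partner, which on the simulated target reads 35.2%. In the neighbour flask kept at 65 °C, target 16.5% and free partner 6.0% leave an unplaced partner of 47.5%, and its isomer of the product stands at 61.3%.

(Readings and results are simulated from invented constants, and the scatter is random.)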